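**Retrosynthetic overview**

1. The strategy rests on one feature: the ether oxygen joining C5 and C10 of the 11-oxabicyclo[4.4.1]undecane core (two oxepanes sharing one oxygen inside a cyclodecane) lies on the C5–C10 fusion bond of a eudesmane decalin, and the C4=C15 methylene beside C5 is the olefin a singlet-oxygen ene reaction leaves when it places a peroxide on C5.
2. Late stage: C1=C2 by ketone dehydrogenation, C3=O by allylic oxidation next to the C4=C15 olefin, angelate by acylation of the 8β-alcohol.
3. Core: C5–H from a bridgehead ketal acetate; the C5–O–C10 bridge from a Criegee shift of C10 from C5 to oxygen in a 5α-hydroperoxy-eudesm-4(15)-en-12,6α-olide, the ene product of the 4-ene.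
4. Start: (+)-alantolactone brings rings A and B, C7, C8, C10 and the methylene lactone; α-epoxidation, epoxide-to-allyl-silyl-ether isomerisation and a lactone switch from O8 to O6 lead to the 4-ene.
5. Ring order: decalin and a lactone are bought; the 6α,12-lactone is closed in step 5; both oxepane rings and the ten-membered carbocycle arise together in step 7; no ring is formed afterwards.

Key step: step 7

Remark on the chemistry: carbon numbers and α/β face labels are those of the eudesmane skeleton of alantolactone and are kept for the ring-expanded 5,10-epoxygermacranes. The C3 configuration of alcohol 17 is of no consequence because C3 becomes a carbonyl. (+)-Alantolactone and angelic acid are taken as commercial.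

**Route**

Step 1
Reactants: 1 (+)-alantolactone
Product: 2 5α,6α-epoxyalantolactone (5α,6α-epoxyeudesm-11(13)-en-12,8β-olide)
Conditions: mCPBA, CH2Cl2, 0 °C
Reagents that add atoms: mCPBA, O=C(OO)c1cccc(Cl)c1
Why: Prilezhaev epoxidation of the only electron-rich olefin; the peracid should approach the α face, away from the axial 10β-methyl and the β-fused lactone, which sets C5 and C6, while the conjugated methylene lactone is too electron-poor to react.

Step 2
Reactants: 2 5α,6α-epoxyalantolactone
Product: 3 6α-(triethylsilyloxy)eudesma-4,11(13)-dien-12,8β-olide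
Conditions: TESOTf, 2,6-lutidine, CH2Cl2, −78 → 0 °C
Reagents that add atoms: triethylsilyl trifluoromethanesulfonate, CC[Si](CC)(CC)OS(=O)(=O)C(F)(F)F
Why: Silyl-triflate-promoted isomerisation of an epoxide to an allylic silyl ether: O-silylation, ionisation at tertiary C5 and loss of H4 from the cation (E1; C10 has no hydrogen) should give the tetrasubstituted 4,5-olefin, and the C6–O bond is never broken, so the 6α configuration is kept.

Step 3
Reactants: 3 6α-(triethylsilyloxy)eudesma-4,11(13)-dien-12,8β-olide
Product: 5 methyl 8β-hydroxy-6α-(triethylsilyloxy)eudesma-4,11(13)-dien-12-oate, via lithium carboxylate 4 (not isolated)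
Conditions: LiOH·H2O (1.1 equiv), THF/H2O, 0 °C → rt; evaporate, PhMe azeotrope; then MeI, DMF, 0 °C → rt; used crude
Reagents that add atoms: lithium hydroxide, [Li+].[OH-]; iodomethane, CI
Why: Saponification of the γ-lactone followed by SN2 O-methylation of the dry carboxylate gives the hydroxy ester without any acidification, so reclosure onto O8 should be avoided; the TES ether tolerates the mild base and no stereocentre is touched.

Step 4
Reactants: 5 methyl 8β-hydroxy-6α-(triethylsilyloxy)eudesma-4,11(13)-dien-12-oate
Product: 6 methyl 8β-(tert-butyldimethylsilyloxy)-6α-(triethylsilyloxy)eudesma-4,11(13)-dien-12-oate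
Conditions: TBSOTf, 2,6-lutidine, CH2Cl2, −78 → 0 °C
Reagents that add atoms: tert-butyldimethylsilyl trifluoromethanesulfonate, CC(C)(C)[Si](C)(C)OS(=O)(=O)C(F)(F)F
Why: Silyl-triflate silylation of the hindered axial secondary alcohol is fast at low temperature and should outrun relactonisation of the γ-hydroxy ester.

Step 5
Reactants: 6 methyl 8β-(tert-butyldimethylsilyloxy)-6α-(triethylsilyloxy)eudesma-4,11(13)-dien-12-oate
Product: 8 8β-(tert-butyldimethylsilyloxy)eudesma-4,11(13)-dien-12,6α-olide (trans-fused, H6 β and H7 α), via hydroxy ester 7 (not isolated)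
Conditions: HF·pyridine, pyridine, THF, 0 °C; then PPTS (cat.), PhMe, 60 °C
Reagents that add atoms: none
Why: Selective desilylation (the TES ether is cleaved far faster than the hindered secondary TBS ether) followed by mild acid-catalysed lactonisation (5-exo-trig transesterification) of the 6α-hydroxyl onto C12; the trans fusion follows from the fixed 6α-oxygen and 7β side chain, and the weak acid avoids ionising allylic C6.

Step 6
Reactants: 8 8β-(tert-butyldimethylsilyloxy)eudesma-4,11(13)-dien-12,6α-olide
Product: 9 5α-hydroperoxy-8β-(tert-butyldimethylsilyloxy)eudesma-4(15),11(13)-dien-12,6α-olide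
Conditions: O2, 5,10,15,20-tetraphenylporphyrin (cat.), hν (visible), CH2Cl2, −20 °C
Reagents that add atoms: oxygen, O=O
Why: Schenck ene reaction of singlet oxygen with the tetrasubstituted olefin on the α face (the β face is blocked by the axial 10β-methyl and 8β-silyloxy groups); oxygen must bond to C5 because α-face allylic hydrogens exist only on the C4 substituents (C10 has none, H6 is β), and abstraction from C15 gives the 4(15)-ene and sets C5, the 3-ene regioisomer being the expected by-product to be removed by chromatography.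

Step 7
Reactants: 9 5α-hydroperoxy-8β-(tert-butyldimethylsilyloxy)eudesma-4(15),11(13)-dien-12,6α-olide
Product: 11 5-acetoxy-8β-(tert-butyldimethylsilyloxy)-5,10-epoxygermacra-4(15),11(13)-dien-12,6α-olide (bridgehead ketal acetate of the 11-oxabicyclo[4.4.1]undecane, acetate and 10-methyl on the outer face), via peracetate 10 (not isolated)
Conditions: Ac2O, pyridine, DMAP (cat.), CH2Cl2, 0 °C → rt, dark
Reagents that add atoms: acetic anhydride, CC(=O)OC(C)=O
Why: Proposed new method: O-acetylation of the tertiary hydroperoxide gives peracetate 10, and heterolysis of its O–O bond is concerted with a 1,2-shift of the C5–C10 bond to the inner oxygen (Criegee rearrangement), so that this oxygen becomes the C5–O–C10 bridge and C5 becomes an oxocarbenium carbon that the departing acetate recaptures. The closest known reaction type is the Criegee rearrangement of 9-decalyl peresters to 1-acyloxy-11-oxabicyclo[4.4.1]undecanes, which has not been shown for an ene-derived allylic hydroperoxide flanked by an acyloxy-bearing carbon. Both oxepane rings are closed in this single event by ring expansion (oxygen insertion into the decalin fusion bond), not by end-to-end cyclisation, and the ten-membered carbocycle appears at the same time. C10 keeps its configuration because the shift is suprafacial with retention at the migrating carbon, and C5 is dictated by the one-atom bridge, since acetate can reach the bridgehead cation only from the outer face. The step needs migration of C10 in preference to C4 or C6: C10 is a fully substituted alkyl carbon of the highest migratory aptitude, C4 is vinylic and C6 is deactivated by the lactone oxygen, which is why the lactone was moved to O6 beforehand. Rotation about the C5–O bond lets the C5–C10 bond lie antiperiplanar to the O–O bond.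

Step 8
Reactants: 11 5-acetoxy-8β-(tert-butyldimethylsilyloxy)-5,10-epoxygermacra-4(15),11(13)-dien-12,6α-olide
Product: 12 8β-(tert-butyldimethylsilyloxy)-5,10-epoxygermacra-4(15),11(13)-dien-12,6α-olide (H5 on the outer face, cis to H6)
Conditions: Et3SiH, TMSOTf (cat.), CH2Cl2, −78 → −40 °C
Reagents that add atoms: none
Why: Ionic hydrogenation of a ketal ester, as in the reductive deoxygenation of ketosyl acetates: the silyl triflate ionises the acetate to the oxygen-bridged oxocarbenium ion and Et3SiH should deliver hydride to C5 from the only open (outer) face, 1,2-addition at the oxocarbenium carbon being expected over attack at C15.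

Step 9
Reactants: 12 8β-(tert-butyldimethylsilyloxy)-5,10-epoxygermacra-4(15),11(13)-dien-12,6α-olide
Product: 13 8β-hydroxy-5,10-epoxygermacra-4(15),11(13)-dien-12,6α-olide
Conditions: HF·pyridine, THF, 0 °C → rt
Reagents that add atoms: none
Why: Fluoride-mediated desilylation under mildly acidic conditions, which spare the base-sensitive α-methylene lactone and the bridged ether.

Step 10
Reactants: 13 8β-hydroxy-5,10-epoxygermacra-4(15),11(13)-dien-12,6α-olide; 14 angelic acid ((Z)-2-methylbut-2-enoic acid)
Product: 16 8β-angeloyloxy-5,10-epoxygermacra-4(15),11(13)-dien-12,6α-olide, via mixed anhydride 15 (not isolated)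
Conditions: 14, 2,4,6-Cl3C6H2COCl, Et3N, PhMe, rt; then 13, 75 °C (no DMAP)
Reagents that add atoms: none
Why: Yamaguchi esterification through the mixed anhydride, whose shielded aroyl carbonyl directs the alcohol to the angeloyl carbonyl; leaving out the nucleophilic catalyst should suppress Z to E isomerisation to the tiglate, and C8 is untouched because only the O–H bond reacts.

Step 11
Reactants: 16 8β-angeloyloxy-5,10-epoxygermacra-4(15),11(13)-dien-12,6α-olide
Product: 17 8β-angeloyloxy-3-hydroxy-5,10-epoxygermacra-4(15),11(13)-dien-12,6α-olide (hydroxyl expected on the outer face of its oxepane, cis to H5)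
Conditions: SeO2 (cat.), t-BuOOH, CH2Cl2, 0 °C → rt
Reagents that add atoms: selenium dioxide, O=[Se]=O; tert-butyl hydroperoxide, CC(C)(C)OO
Why: Sharpless catalytic SeO2 allylic hydroxylation (ene reaction then [2,3]-sigmatropic shift) of the electron-rich 1,1-disubstituted olefin; C3 is the only allylic C–H that can enter the ene step because C5 is a bridgehead, and the conjugated olefins of the lactone and the angelate are too electron-poor to compete.

Step 12
Reactants: 17 8β-angeloyloxy-3-hydroxy-5,10-epoxygermacra-4(15),11(13)-dien-12,6α-olide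
Product: 18 8β-angeloyloxy-3-oxo-5,10-epoxygermacra-4(15),11(13)-dien-12,6α-olide
Conditions: Dess–Martin periodinane, CH2Cl2, 0 °C → rt
Reagents that add atoms: none
Why: Dess–Martin oxidation of the secondary allylic alcohol under non-basic conditions, which should leave the resulting α-methylene ketone and the other Michael acceptors intact.

Step 13
Reactants: 18 8β-angeloyloxy-3-oxo-5,10-epoxygermacra-4(15),11(13)-dien-12,6α-olide
Product: 19 8β-angeloyloxy-3-oxo-5,10-epoxygermacra-1,4(15),11(13)-trien-12,6α-olide (target CNP0335602.1)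
Conditions: IBX (2-iodoxybenzoic acid), DMSO/PhF, 70 °C
Reagents that add atoms: none
Why: IBX dehydrogenation of a ketone to an enone; the ketone can enolise only toward C2 (C4 is sp2) and C1 is flanked by quaternary C10, so the new olefin can only be C1=C2, cis within its seven-membered ring.

**Compound list**

1 | (+)-alantolactone (eudesma-5,11(13)-dien-12,8β-olide) | C[C@H]1CCC[C@]2(C1=C[C@H]3[C@@H](C2)OC(=O)C3=C)C | starting material
2 | 5α,6α-epoxyalantolactone | C[C@H]1CCC[C@@]2(C)[C@]13O[C@H]3[C@H]4[C@@H](C2)OC(=O)C4=C | intermediate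
3 | 6α-(triethylsilyloxy)eudesma-4,11(13)-dien-12,8β-olide | CC1=C2[C@@H](O[Si](CC)(CC)CC)[C@H]3[C@@H](C[C@@]2(C)CCC1)OC(=O)C3=C | intermediate
4 | lithium 8β-hydroxy-6α-(triethylsilyloxy)eudesma-4,11(13)-dien-12-oate | CC1=C2[C@@H](O[Si](CC)(CC)CC)[C@@H]([C@@H](C[C@@]2(C)CCC1)O)C(=C)C(=O)[O-].[Li+] | intermediate
5 | methyl 8β-hydroxy-6α-(triethylsilyloxy)eudesma-4,11(13)-dien-12-oate | CC1=C2[C@@H](O[Si](CC)(CC)CC)[C@@H]([C@@H](C[C@@]2(C)CCC1)O)C(=C)C(=O)OC | intermediate
6 | methyl 8β-(tert-butyldimethylsilyloxy)-6α-(triethylsilyloxy)eudesma-4,11(13)-dien-12-oate | CC1=C2[C@@H](O[Si](CC)(CC)CC)[C@@H]([C@@H](C[C@@]2(C)CCC1)O[Si](C)(C)C(C)(C)C)C(=C)C(=O)OC | intermediate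
7 | methyl 8β-(tert-butyldimethylsilyloxy)-6α-hydroxyeudesma-4,11(13)-dien-12-oate | CC1=C2[C@@H](O)[C@@H]([C@@H](C[C@@]2(C)CCC1)O[Si](C)(C)C(C)(C)C)C(=C)C(=O)OC | intermediate
8 | 8β-(tert-butyldimethylsilyloxy)eudesma-4,11(13)-dien-12,6α-olide | C=C1C(=O)O[C@H]2[C@H]1[C@H](O[Si](C)(C)C(C)(C)C)C[C@@]1(C)CCCC(C)=C21 | intermediate
9 | 5α-hydroperoxy-8β-(tert-butyldimethylsilyloxy)eudesma-4(15),11(13)-dien-12,6α-olide | C=C1C(=O)O[C@H]2[C@H]1[C@H](O[Si](C)(C)C(C)(C)C)C[C@@]1(C)CCCC(=C)[C@]21OO | intermediate
10 | 5α-(acetylperoxy)-8β-(tert-butyldimethylsilyloxy)eudesma-4(15),11(13)-dien-12,6α-olide | C=C1C(=O)O[C@H]2[C@H]1[C@H](O[Si](C)(C)C(C)(C)C)C[C@@]1(C)CCCC(=C)[C@]21OOC(C)=O | intermediate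
11 | 5-acetoxy-8β-(tert-butyldimethylsilyloxy)-5,10-epoxygermacra-4(15),11(13)-dien-12,6α-olide | C=C1C(=O)O[C@H]2[C@H]1[C@H](O[Si](C)(C)C(C)(C)C)C[C@@]1(C)CCCC(=C)[C@]2(OC(C)=O)O1 | intermediate
12 | 8β-(tert-butyldimethylsilyloxy)-5,10-epoxygermacra-4(15),11(13)-dien-12,6α-olide | C=C1C(=O)O[C@H]2[C@H]1[C@H](O[Si](C)(C)C(C)(C)C)C[C@@]1(C)CCCC(=C)[C@@H]2O1 | intermediate
13 | 8β-hydroxy-5,10-epoxygermacra-4(15),11(13)-dien-12,6α-olide | C=C1C(=O)O[C@H]2[C@H]1[C@H](O)C[C@@]1(C)CCCC(=C)[C@@H]2O1 | intermediate
14 | angelic acid, (Z)-2-methylbut-2-enoic acid | C/C=C(/C)C(=O)O | starting material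
15 | angelic 2,4,6-trichlorobenzoic anhydride | C/C=C(/C)C(=O)OC(=O)c1c(Cl)cc(Cl)cc1Cl | intermediate
16 | 8β-angeloyloxy-5,10-epoxygermacra-4(15),11(13)-dien-12,6α-olide | C=C1C(=O)O[C@H]2[C@H]1[C@H](OC(=O)/C(C)=C\C)C[C@@]1(C)CCCC(=C)[C@@H]2O1 | intermediate
17 | 8β-angeloyloxy-3-hydroxy-5,10-epoxygermacra-4(15),11(13)-dien-12,6α-olide | C=C1C(=O)O[C@H]2[C@H]1[C@H](OC(=O)/C(C)=C\C)C[C@@]1(C)CC[C@H](O)C(=C)[C@@H]2O1 | intermediate
18 | 8β-angeloyloxy-3-oxo-5,10-epoxygermacra-4(15),11(13)-dien-12,6α-olide | C=C1C(=O)O[C@H]2[C@H]1[C@H](OC(=O)/C(C)=C\C)C[C@@]1(C)CCC(=O)C(=C)[C@@H]2O1 | intermediate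
19 | 8β-angeloyloxy-3-oxo-5,10-epoxygermacra-1,4(15),11(13)-trien-12,6α-olide (CNP0335602.1) | C=C1C(=O)O[C@H]2[C@H]1[C@H](OC(=O)/C(C)=C\C)C[C@@]1(C)C=CC(=O)C(=C)[C@@H]2O1 | target

**Step count**

Total step count: 13. Longest linear sequence: 13 steps (1 to 19); angelic acid 14 is bought and enters at step 10.

**Steps most likely to fail**

1. Step 7 (Criegee shift). The perester may ionise with migration of the vinylic C4 (Hock-type cleavage to a seco enol ether), the allylic peroxide may transpose to C15, or the peracetate may be too inert to ionise.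

2. Step 8 (silane reduction). Hydride may be delivered to C15 of the allyl-type oxocarbenium ion instead of C5, or ionisation of the twisted bridgehead ketal may be so slow that the Lewis acid attacks the silyl ether first.

3. Step 3 (lactone opening and ester capture). Hydroxide may add to the methylene lactone in conjugate fashion, or the γ-hydroxy ester may reclose to the 8,12-lactone before it is silylated. The fallback sets out from 3 and comes back at 8, and opens the lactone by reduction instead of hydrolysis.
   - DIBAL-H (CH2Cl2, −78 → 0 °C) would give 6α-(triethylsilyloxy)eudesma-4,11(13)-diene-8β,12-diol F1.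
   - TBSOTf/2,6-lutidine would silylate both hydroxyls to 8β,12-bis(tert-butyldimethylsilyloxy)-6α-(triethylsilyloxy)eudesma-4,11(13)-diene F2.
   - HF·pyridine would remove the TES group and the primary allylic TBS group but not the hindered secondary one, giving 8β-(tert-butyldimethylsilyloxy)eudesma-4,11(13)-diene-6α,12-diol F3.
   - TEMPO (cat.)/PhI(OAc)2 oxidative lactonisation (primary alcohol to aldehyde, lactol, lactone) would give 8.

**Further compounds**

F1 | step 3 | 6α-(triethylsilyloxy)eudesma-4,11(13)-diene-8β,12-diol | CC1=C2[C@@H](O[Si](CC)(CC)CC)[C@@H]([C@@H](C[C@@]2(C)CCC1)O)C(=C)CO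
F2 | step 3 | 8β,12-bis(tert-butyldimethylsilyloxy)-6α-(triethylsilyloxy)eudesma-4,11(13)-diene | CC1=C2[C@@H](O[Si](CC)(CC)CC)[C@@H]([C@@H](C[C@@]2(C)CCC1)O[Si](C)(C)C(C)(C)C)C(=C)CO[Si](C)(C)C(C)(C)C
F3 | step 3 | 8β-(tert-butyldimethylsilyloxy)eudesma-4,11(13)-diene-6α,12-diol | CC1=C2[C@@H](O)[C@@H]([C@@H](C[C@@]2(C)CCC1)O[Si](C)(C)C(C)(C)C)C(=C)CO
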